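Labdane numbering is used; unprimed atoms belong to the half with the 11,12-double bond, primed atoms to the other. Both halves are andrographolide skeletons, so everything rests on forming C15–C12′ last, between the γ-carbon of the unprimed butenolide and the primed side-chain methine. The key step exploits the endocyclic C13′=C14′ bond of the primed butenolide ring, the footprint of an SN2′ displacement: a 2-silyloxyfuran adds through C15 to the exocyclic C12′ of an andrographolide 14′-acetate, anti to the acetate, which then leaves. One operation forms the bond, sets C15 and C12′, relays and erases the purchased C14′ centre and creates the primed butenolide. Both partners derive from one acetate.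

Key step: step 4

Remark on the chemistry: andrographolide, the bulk labdane lactone from Andrographis paniculata, is taken as the commercial starting material. It supplies all stereocentres of both decalins and the C14 carbinol centre that is used as the relay.

Step 1
Reactants: 1 andrographolide
Product: 2 3,19-O-isopropylideneandrographolide
Conditions: 2,2-dimethoxypropane, pyridinium p-toluenesulfonate (cat.), CH2Cl2–DMSO, 40 °C
Reagents that add atoms: 2,2-dimethoxypropane, COC(C)(C)OC
Why: Acid-catalysed transketalisation should engage only the 3,19-diol, the one pair of hydroxyls that can close a six-membered 1,3-dioxane, and should leave the allylic 14-OH free; no stereocentre is touched.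

Step 2
Reactants: 2 3,19-O-isopropylideneandrographolide
Product: 3 14-O-acetyl-3,19-O-isopropylideneandrographolide
Conditions: Ac2O, pyridine, 4-(dimethylamino)pyridine (cat.), CH2Cl2, 0 °C
Reagents that add atoms: acetic anhydride, CC(=O)OC(C)=O
Why: Nucleophile-catalysed O-acylation of the only free hydroxyl should proceed with retention at C14 (the C–O bond is not broken), and the weak base and low temperature should hold back loss of the new allylic acetate.

Step 3
Reactants: 3 14-O-acetyl-3,19-O-isopropylideneandrographolide
Product: 5 2-(tert-butyldimethylsilyloxy)-3-dienylfuran acetonide (silyl dienol ether of 4), via dienyl butenolide acetonide 4 (not isolated)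
Conditions: DBU (1.2 equiv), CH2Cl2, 0 °C → rt; then Et3N (4 equiv), t-BuMe2SiOSO2CF3 (2.5 equiv), 0 °C
Reagents that add atoms: tert-butyldimethylsilyl trifluoromethanesulfonate, CC(C)(C)[Si](C)(C)OS(=O)(=O)C(F)(F)F
Why: DBU should remove a C11 proton (γ to the lactone carbonyl) so that the extended enolate expels the C14 acetate (vinylogous E1cB 1,4-elimination) to give the conjugated 11E-ene butenolide 4, the E geometry being the thermodynamic one; soft enolisation at C15 with silyl triflate and Et3N should then give the aromatic 2-silyloxyfuran, with no new stereocentre formed.

Step 4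
Reactants: 3 14-O-acetyl-3,19-O-isopropylideneandrographolide; 5 2-(tert-butyldimethylsilyloxy)-3-dienylfuran acetonide
Product: 7 bis-acetonide of the target, via silyl ketene acetal adduct 6 (not isolated)
Conditions: 5 (1.4 equiv), HN(SO2CF3)2 (10 mol %, premixed with 5), CH2Cl2, −78 → −40 °C; then Et3N
Reagents that add atoms: none
Why: The silyl triflimide formed from the acid and a little 5 should silylate the lactone carbonyl of 3; C15 of the furan then attacks the activated exocyclic C12′, the furanium gives up its silyl group, and the β-acetoxy silyl ketene acetal 6 ionises to the C13′=C14′ butenolide with loss of silyl acetate, so the Lewis acid turns over. The closest known reaction types are the vinylogous Mukaiyama–Michael addition of 2-silyloxyfurans and the SN2′ addition–elimination of Morita–Baylis–Hillman-type acetates, the course that 14-O-acyl andrographolides take with heteroatom nucleophiles. No ring is closed; the furan and the alkylidene lactone are each converted into a butenolide. C12′ is controlled by the C14′ acetate, which stands roughly perpendicular to the enoate plane and shields its own face, so attack anti to the C–O bond on the E,14′S acceptor should give 12′S before C14′ is flattened. C15 is controlled by the relative topicity: a compact endo (Diels–Alder-like) approach, with the lactone carbonyl C16′ over C13–C14 of the furan and the furan oxygen on the C11′ side, should give 15R. The step needs attack through C15 and not through C13 or C11 of the dienyl silyloxyfuran, which the large C5 coefficient of the furan and the shielding of C11 by the decalin should secure, and it needs the ketals and 8(17)-methylenes to survive, which the low temperature and the absence of free acid should allow.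

Step 5
Reactants: 7 bis-acetonide of the target
Product: 8 target dimer, (15R,12′S)-15-(14′-deoxyandrographolid-12′-yl)-14-deoxy-11,12-didehydroandrographolide
Conditions: AcOH–H2O (7:3), rt
Reagents that add atoms: none
Why: Mild acid-catalysed ketal hydrolysis should free both 3,19-diols; the medium is too weak to protonate the exocyclic methylenes or to enolise the butenolides, so C15 and C12′ should keep their configuration.

Compound list
1 | andrographolide (E-12-ene, 14S-hydroxy-16,15-olide of the ent-labda-8(17)-ene-3,19-diol) | C=C1CC[C@@H]2[C@](C)(CO)[C@H](O)CC[C@@]2(C)[C@@H]1C/C=C1/C(=O)OC[C@H]1O | starting material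
2 | 3,19-O-isopropylideneandrographolide (14-OH free) | C=C1CC[C@@H]2[C@]3(C)COC(C)(C)O[C@@H]3CC[C@@]2(C)[C@@H]1C/C=C1/C(=O)OC[C@H]1O | intermediate
3 | 14-O-acetyl-3,19-O-isopropylideneandrographolide | C=C1CC[C@@H]2[C@]3(C)COC(C)(C)O[C@@H]3CC[C@@]2(C)[C@@H]1C/C=C1/C(=O)OC[C@H]1OC(C)=O | intermediate
4 | 3,19-O-isopropylidene-14-deoxy-11,12-didehydroandrographolide (11E-ene, 13-ene butenolide; not isolated) | C=C1CC[C@@H]2[C@]3(C)COC(C)(C)O[C@@H]3CC[C@@]2(C)[C@@H]1/C=C/C1=CCOC1=O | intermediate
5 | 2-(tert-butyldimethylsilyloxy)furan derived from 4 (furan C3 carries the E-vinyl decalin acetonide; furan C5 is C15) | C=C1CC[C@@H]2[C@]3(C)COC(C)(C)O[C@@H]3CC[C@@]2(C)[C@@H]1/C=C/c1ccoc1O[Si](C)(C)C(C)(C)C | intermediate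
6 | Michael adduct: 15R,12′S-linked dimer with the primed lactone as its tert-butyldimethylsilyl ketene acetal and the 14′S-acetate still in place (not isolated) | C=C1CC[C@@H]2[C@]3(C)COC(C)(C)O[C@@H]3CC[C@@]2(C)[C@@H]1/C=C/C1=C[C@H]([C@@H](C[C@@H]2C(=C)CC[C@@H]3[C@]4(C)COC(C)(C)O[C@@H]4CC[C@]32C)C2=C(O[Si](C)(C)C(C)(C)C)OC[C@H]2OC(C)=O)OC1=O | intermediate
7 | 3,19:3′,19′-bis-O-isopropylidene derivative of the target (15R,12′S) | C=C1CC[C@@H]2[C@]3(C)COC(C)(C)O[C@@H]3CC[C@@]2(C)[C@@H]1/C=C/C1=C[C@H]([C@@H](C[C@@H]2C(=C)CC[C@@H]3[C@]4(C)COC(C)(C)O[C@@H]4CC[C@]32C)C2=CCOC2=O)OC1=O | intermediate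
8 | target dimer, (15R,12′S)-15-(14′-deoxyandrographolid-12′-yl)-14-deoxy-11,12-didehydroandrographolide | C=C1CC[C@@H]2[C@](C)(CO)[C@H](O)CC[C@@]2(C)[C@@H]1/C=C/C1=C[C@H]([C@@H](C[C@@H]2C(=C)CC[C@@H]3[C@](C)(CO)[C@H](O)CC[C@]32C)C2=CCOC2=O)OC1=O | target

Total step count: 5. Longest linear sequence: 5 steps (1 → 2 → 3 → 5 → 7 → 8; compound 3 enters step 4 a second time as the electrophile).

Steps most likely to fail

1. Step 4. The silyl Lewis acid may engage the ketals or ionise the acetate instead of activating the enoate, or the furan may approach exo and so invert C15. Fallback (Lewis-acid-free anionic manifold, setting out from 2 and 4 and returning at 7): 2 is treated with di-tert-butyl dicarbonate and catalytic 4-(dimethylamino)pyridine in CH2Cl2 at 0 °C to give 14-O-(tert-butoxycarbonyl)-3,19-O-isopropylideneandrographolide F1. Butenolide 4 is obtained by stopping step 3 after the DBU stage and isolating it. F1 and 4 are combined with catalytic Cs2CO3 in THF at −40 °C, or with solid K2CO3 and N-benzylcinchonidinium or N-benzylcinchoninium bromide (whichever pseudoenantiomer leads to 15R) if reagent control of the C15 face is wanted. The C15 dienolate of 4 should add to C12′ anti to the carbonate, the carbonate should leave by E1cB to give 7, and its decarboxylation releases tert-butoxide as the base for the next turnover (direct vinylogous Michael addition–elimination of a butenolide with a Morita–Baylis–Hillman-type carbonate). The competing C11′ deprotonation of F1 would only return 4.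

2. Step 3. The amidine and the acetate may interfere with the silyl triflate in the one-pot, leaving the elimination incomplete so that unchanged 3 is enolised and silylated. Fallback (setting out from 1 and returning at 5): 1 is dehydrated directly over neutral Al2O3 in refluxing pyridine to 14-deoxy-11,12-didehydroandrographolide F2, which can also be purchased. F2 is ketalised as in step 1 to 4, which is purified. Compound 4 alone is then silylated with Et3N and t-BuMe2SiOSO2CF3 in CH2Cl2 at 0 °C to give 5, so the diene no longer comes from the acetate and no elimination runs beside the silylation.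

3. Step 2. The base may trigger vinylogous E1cB loss of the acetate as soon as it forms, eroding 3 toward 4. Fallback (reversed order without base, setting out from 1 and returning at 3): unprotected 1 is transesterified with vinyl acetate over immobilised lipase B from Candida antarctica in acetone at 40 °C. Acylation is expected at the unhindered allylic 14-OH and not at the neopentylic 19-OH or the hindered 3-OH, to give 14-O-acetylandrographolide F3. F3 is then ketalised under the acidic conditions of step 1 to give 3.

Further compounds
F1 | step 4 | 14-O-(tert-butoxycarbonyl)-3,19-O-isopropylideneandrographolide | C=C1CC[C@@H]2[C@]3(C)COC(C)(C)O[C@@H]3CC[C@@]2(C)[C@@H]1C/C=C1/C(=O)OC[C@H]1OC(=O)OC(C)(C)C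
F2 | step 3 | 14-deoxy-11,12-didehydroandrographolide | C=C1CC[C@@H]2[C@](C)(CO)[C@H](O)CC[C@@]2(C)[C@@H]1/C=C/C1=CCOC1=O
F3 | step 2 | 14-O-acetylandrographolide | C=C1CC[C@@H]2[C@](C)(CO)[C@H](O)CC[C@@]2(C)[C@@H]1C/C=C1/C(=O)OC[C@H]1OC(C)=O
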